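## Retrosynthetic overview

- **Feature:** the phenolic O of ring B, the two ring B carbons bearing that O and the side chain, C8 (the CH–CH3 methine) and C7 (the carbinol CH carrying the 3,4-dimethoxyphenyl ring A) make up five atoms of a six-membered lactone (ring C). One extra carbonyl carbon between O and C7 completes it, giving a 3-aryl-4-methylcoumarin with C4 = C8 and C3 = C7.
- **Disconnections:** the para allyl group comes from a para-Claisen rearrangement of the phenol O-allyl ether. The C7–OH comes from Baeyer–Villiger excision of the extra carbon (methyl ketone, retention). The ketone comes from the trans dihydrocoumarin through a Weinreb amide.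
- **Stereocentres:** both come from the flat coumarin. Enantioselective copper hydride 1,4-reduction sets C8, and base equilibration inside the ring sets C7 trans. The coumarin is made in one condensation from two bought arenes.
- **Ring order:** rings A and B are bought. Lactone ring C is the only ring formed (step 1) and is opened again in step 3.
- **End game order:** the phenol passes the peracid step as a silyl ether and is allylated afterwards, because a slow ketone oxidation would compete with epoxidation of an allyl ether. The Claisen step is run on the free C7 alcohol rather than on an ionisable benzylic acetate.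

Key step: step 2

Assumption: the sense of induction cannot be predicted with certainty for this alkene, so DTBM-SEGPHOS is defined as the enantiomer that directs hydride delivery to the face giving (4R), both hands of the ligand being equally available.

## Route

Step 1
Reactants: 1 1-(2-hydroxy-3-methoxyphenyl)ethanone; 2 3,4-dimethoxyphenylacetic acid
Product: 5 3-(3,4-dimethoxyphenyl)-8-methoxy-4-methylcoumarin, via mixed anhydride 3 (not isolated), via aryl ester 4 (not isolated)
Conditions: Ac2O, Et3N, 115 °C
Reagents that add atoms: none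
Why: Perkin–Oglialoro coumarin synthesis, in which Ac2O turns 2 into mixed anhydride 3, this acylates the phenol of 1 to aryl ester 4, and the doubly activated benzylic CH2 of 4 is deprotonated by Et3N and closes onto the neighbouring acetyl carbonyl in an intramolecular aldol condensation driven by conjugation, a route well established for 3-aryl-4-methylcoumarins.

Step 2
Reactants: 5 3-(3,4-dimethoxyphenyl)-8-methoxy-4-methylcoumarin
Product: 8 (3S,4R)-trans-3-(3,4-dimethoxyphenyl)-8-methoxy-4-methyl-3,4-dihydrocoumarin, via silyl ketene acetal 6 (not isolated), via cis lactone 7 (not isolated)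
Conditions: Cu(OAc)2 (5 mol %), DTBM-SEGPHOS (5.5 mol %, enantiomer giving 4R in 8), (EtO)2MeSiH (1.3 equiv), toluene, rt to 40 °C; AcOH, THF–H2O, 0 °C; crude, DBU (0.2 equiv), toluene, rt
Reagents that add atoms: none
Why: Proposed new method: the ligated monovalent copper hydride generated from Cu(OAc)2, the bisphosphine and the silane hydrocuprates the polarised C3=C4 bond of 5 in the 1,4 sense, hydride going to C4 (C8 of the target), and σ-bond metathesis of the copper enolate with the silane releases silyl ketene acetal 6 and regenerates the hydride. The closest known reaction type is the copper hydride-catalysed enantioselective conjugate reduction of 4-substituted coumarins and of β,β-disubstituted unsaturated esters and lactones; not yet shown is the added 3-aryl group that makes the alkene tetrasubstituted, which should slow hydride transfer sterically but also lowers the LUMO and stabilises the enolate, while the flat bicyclic lactone leaves both faces open to the catalyst. No ring is closed or opened and no skeletal bond is made, only the C4–H and C3–H bonds. C4 is set under catalyst control, the chiral pocket of the bisphosphine telling apart the two faces of a planar substrate whose alkene geometry is fixed by the ring. C3 is set under substrate control: protonation of 6 may first deliver cis lactone 7 (proton anti to the methyl group), but the α-aryl lactone C–H is acidic enough for catalytic DBU to equilibrate it through the enolate to trans lactone 8, with aryl and methyl on opposite faces. The step needs 1,4- over 1,2-chemoselectivity, secured by leaving out any alcohol additive and limiting the silane, so that the reduced material stays masked as 6 until the quench and the reactive aryl ester carbonyl never meets the hydride.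

Step 3
Reactants: 8 (3S,4R)-trans-3-(3,4-dimethoxyphenyl)-8-methoxy-4-methyl-3,4-dihydrocoumarin
Product: 9 (2S,3R)-2-(3,4-dimethoxyphenyl)-3-(2-hydroxy-3-methoxyphenyl)-N-methoxy-N-methylbutanamide
Conditions: MeNH(OMe)·HCl, AlMe3, CH2Cl2, 0 °C; Rochelle salt work-up
Reagents that add atoms: N,O-dimethylhydroxylamine hydrochloride, CNOC.Cl
Why: Weinreb aminolysis of a lactone with an aluminium amide, in which the aryl ester is an activated acyl donor that opens at 0 °C under Lewis acidic and only weakly basic conditions, so the epimerisable C7–H and the C8 centre stay as set.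

Step 4
Reactants: 9 (2S,3R)-2-(3,4-dimethoxyphenyl)-3-(2-hydroxy-3-methoxyphenyl)-N-methoxy-N-methylbutanamide
Product: 10 (2S,3R)-3-[2-(tert-butyldimethylsilyloxy)-3-methoxyphenyl]-2-(3,4-dimethoxyphenyl)-N-methoxy-N-methylbutanamide
Conditions: TBSCl, imidazole, DMF, rt
Reagents that add atoms: tert-butyldimethylsilyl chloride, CC(C)(C)[Si](C)(C)Cl
Why: Imidazole-promoted silyl ether formation at the phenol, which blocks relactonisation, removes the acidic proton before the Grignard step and shields ring B from the peracid, while imidazole is too weak a base to touch the α-aryl amide C–H.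

Step 5
Reactants: 10 (2S,3R)-3-[2-(tert-butyldimethylsilyloxy)-3-methoxyphenyl]-2-(3,4-dimethoxyphenyl)-N-methoxy-N-methylbutanamide
Product: 12 (3S,4R)-4-[2-(tert-butyldimethylsilyloxy)-3-methoxyphenyl]-3-(3,4-dimethoxyphenyl)pentan-2-one, via magnesium hemiaminal chelate 11 (not isolated)
Conditions: MeMgBr, THF, −20 to 0 °C; cold pH 7 buffer
Reagents that add atoms: methylmagnesium bromide, C[Mg]Br
Why: Weinreb ketone synthesis, in which MeMgBr adds once to give chelate 11 that holds until the cold neutral quench, so no second addition takes place and the enolisable α-aryl ketone never meets the basic reagent, in line with the behaviour of Weinreb amides of 2-arylpropionic acids, which keep their configuration.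

Step 6
Reactants: 12 (3S,4R)-4-[2-(tert-butyldimethylsilyloxy)-3-methoxyphenyl]-3-(3,4-dimethoxyphenyl)pentan-2-one
Product: 14 (1S,2S)-2-[2-(tert-butyldimethylsilyloxy)-3-methoxyphenyl]-1-(3,4-dimethoxyphenyl)propyl acetate, via Criegee adduct 13 (not isolated)
Conditions: mCPBA, NaHCO3, CH2Cl2, 0 °C to rt
Reagents that add atoms: 3-chloroperoxybenzoic acid, O=C(OO)c1cccc(Cl)c1
Why: Baeyer–Villiger oxidation, in which the secondary electron-rich benzylic C7 of Criegee adduct 13 migrates far better than methyl and does so with retention, turning the C7–C(=O) bond into the C7–O bond of the (7S) acetate, while no alkene is present at this stage and the NaHCO3 buffer keeps acid away from the ionisable benzylic ester.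

Step 7
Reactants: 14 (1S,2S)-2-[2-(tert-butyldimethylsilyloxy)-3-methoxyphenyl]-1-(3,4-dimethoxyphenyl)propyl acetate
Product: 15 2-[(1S,2S)-1-(3,4-dimethoxyphenyl)-1-hydroxypropan-2-yl]-6-methoxyphenol
Conditions: K2CO3, MeOH, rt
Reagents that add atoms: none
Why: Base-catalysed methanolysis, in which methoxide attacks the acetate carbonyl and the silicon of the aryl silyl ether (phenoxide being a good leaving group), and neither event touches the C7–O bond, so both configurations are kept.

Step 8
Reactants: 15 2-[(1S,2S)-1-(3,4-dimethoxyphenyl)-1-hydroxypropan-2-yl]-6-methoxyphenol; 16 allyl bromide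
Product: 17 (1S,2S)-2-[2-(allyloxy)-3-methoxyphenyl]-1-(3,4-dimethoxyphenyl)propan-1-ol
Conditions: K2CO3, acetone, reflux
Reagents that add atoms: allyl bromide 16, C=CCBr
Why: Williamson ether synthesis, in which K2CO3 deprotonates only the phenol, several pKa units more acidic than the benzylic alcohol, and the phenoxide displaces bromide from 16 in an SN2 reaction.

Step 9
Reactants: 17 (1S,2S)-2-[2-(allyloxy)-3-methoxyphenyl]-1-(3,4-dimethoxyphenyl)propan-1-ol
Product: 20 4-allyl-2-[(1S,2S)-1-(3,4-dimethoxyphenyl)-1-hydroxypropan-2-yl]-6-methoxyphenol, via ortho dienone 18 (not isolated), via para dienone 19 (not isolated)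
Conditions: PhNEt2, 195 °C, sealed tube, argon
Reagents that add atoms: none
Why: Aromatic para-Claisen rearrangement, in which the [3,3] shift to a blocked ortho carbon gives ortho dienone 18 that cannot enolise, a Cope [3,3] shift passes the allyl group to the para carbon as para dienone 19 and tautomerisation restores the phenol, while the weakly basic solvent and the poor leaving group ability of a free hydroxyl guard C7 against ionisation and neither stereocentre takes part.

## Compound list

1 | 1-(2-hydroxy-3-methoxyphenyl)ethanone | CC(=O)c1cccc(OC)c1O | starting material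
2 | 3,4-dimethoxyphenylacetic acid | COc1ccc(CC(=O)O)cc1OC | starting material
3 | acetic 2-(3,4-dimethoxyphenyl)acetic anhydride | CC(=O)OC(=O)Cc1ccc(OC)c(OC)c1 | intermediate
4 | 2-acetyl-6-methoxyphenyl 2-(3,4-dimethoxyphenyl)acetate | CC(=O)c1cccc(OC)c1OC(=O)Cc1ccc(OC)c(OC)c1 | intermediate
5 | 3-(3,4-dimethoxyphenyl)-8-methoxy-4-methylcoumarin | COc1cccc2c1OC(=O)C(c1ccc(OC)c(OC)c1)=C2C | intermediate
6 | {[(4S)-3-(3,4-dimethoxyphenyl)-8-methoxy-4-methyl-4H-chromen-2-yl]oxy}diethoxy(methyl)silane (same spatial arrangement at C4 as in 8) | COc1cccc2c1OC(O[Si](C)(OCC)OCC)=C(c1ccc(OC)c(OC)c1)[C@H]2C | intermediate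
7 | (3R,4R)-cis-3-(3,4-dimethoxyphenyl)-8-methoxy-4-methyl-3,4-dihydrocoumarin | COc1cccc2c1OC(=O)[C@@H](c1ccc(OC)c(OC)c1)[C@H]2C | intermediate
8 | (3S,4R)-trans-3-(3,4-dimethoxyphenyl)-8-methoxy-4-methyl-3,4-dihydrocoumarin | COc1cccc2c1OC(=O)[C@H](c1ccc(OC)c(OC)c1)[C@H]2C | intermediate
9 | (2S,3R)-2-(3,4-dimethoxyphenyl)-3-(2-hydroxy-3-methoxyphenyl)-N-methoxy-N-methylbutanamide | CON(C)C(=O)[C@H](c1ccc(OC)c(OC)c1)[C@@H](C)c1cccc(OC)c1O | intermediate
10 | (2S,3R)-3-[2-(tert-butyldimethylsilyloxy)-3-methoxyphenyl]-2-(3,4-dimethoxyphenyl)-N-methoxy-N-methylbutanamide | CON(C)C(=O)[C@H](c1ccc(OC)c(OC)c1)[C@@H](C)c1cccc(OC)c1O[Si](C)(C)C(C)(C)C | intermediate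
11 | bromomagnesium alkoxide of the tetrahedral MeMgBr adduct of 10 (new carbon unspecified) | CON(C)C(C)(O[Mg]Br)[C@H](c1ccc(OC)c(OC)c1)[C@@H](C)c1cccc(OC)c1O[Si](C)(C)C(C)(C)C | intermediate
12 | (3S,4R)-4-[2-(tert-butyldimethylsilyloxy)-3-methoxyphenyl]-3-(3,4-dimethoxyphenyl)pentan-2-one | CC(=O)[C@H](c1ccc(OC)c(OC)c1)[C@@H](C)c1cccc(OC)c1O[Si](C)(C)C(C)(C)C | intermediate
13 | Criegee adduct of 12 with mCPBA (hemiperketal carbon unspecified) | CC(O)(OOC(=O)c1cccc(Cl)c1)[C@H](c1ccc(OC)c(OC)c1)[C@@H](C)c1cccc(OC)c1O[Si](C)(C)C(C)(C)C | intermediate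
14 | (1S,2S)-2-[2-(tert-butyldimethylsilyloxy)-3-methoxyphenyl]-1-(3,4-dimethoxyphenyl)propyl acetate | CC(=O)O[C@H](c1ccc(OC)c(OC)c1)[C@@H](C)c1cccc(OC)c1O[Si](C)(C)C(C)(C)C | intermediate
15 | 2-[(1S,2S)-1-(3,4-dimethoxyphenyl)-1-hydroxypropan-2-yl]-6-methoxyphenol | COc1cccc([C@H](C)[C@H](O)c2ccc(OC)c(OC)c2)c1O | intermediate
16 | allyl bromide | C=CCBr | starting material
17 | (1S,2S)-2-[2-(allyloxy)-3-methoxyphenyl]-1-(3,4-dimethoxyphenyl)propan-1-ol | C=CCOc1c(OC)cccc1[C@H](C)[C@H](O)c1ccc(OC)c(OC)c1 | intermediate
18 | 6-allyl-6-methoxy-2-[(1S,2S)-1-(3,4-dimethoxyphenyl)-1-hydroxypropan-2-yl]cyclohexa-2,4-dien-1-one (quaternary carbon unspecified) | C=CCC1(OC)C=CC=C([C@H](C)[C@H](O)c2ccc(OC)c(OC)c2)C1=O | intermediate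
19 | 4-allyl-2-methoxy-6-[(1S,2S)-1-(3,4-dimethoxyphenyl)-1-hydroxypropan-2-yl]cyclohexa-2,5-dien-1-one (C4 unspecified) | C=CCC1C=C(OC)C(=O)C([C@H](C)[C@H](O)c2ccc(OC)c(OC)c2)=C1 | intermediate
20 | 4-allyl-2-[(1S,2S)-1-(3,4-dimethoxyphenyl)-1-hydroxypropan-2-yl]-6-methoxyphenol (7S,8S) | C=CCc1cc(OC)c(O)c([C@H](C)[C@H](O)c2ccc(OC)c(OC)c2)c1 | target

## Step count and risks

Total step count: 9. Longest linear sequence: 9 (from 1 or 2 to 20).

**1. Step 2.**
- What may go wrong: hydride transfer to the tetrasubstituted alkene may be too slow, the two faces may be poorly told apart, or the lactone carbonyl may be reduced further.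
- Fallback (known chemistry, from 5 back to 8):
  - Heterogeneous hydrogenation (H2, Pd/C, EtOAc–AcOH, 60 °C, pressure), as practised on 3,4-disubstituted coumarins, should give by syn addition the racemic cis lactone F1.
  - Catalytic DBU equilibrates F1 to the racemic trans lactone F2.
  - Aminolysis with (S)-1-phenylethylamine (toluene, 60 °C) turns the racemate into two diastereomers, the (2S,3R)-hydroxy amide F3 and the (2R,3S)-hydroxy amide F4. These are separated by crystallisation or chromatography.
  - Heating F3 with TsOH in toluene closes the lactone again through attack of the neighbouring phenol on the protonated amide and returns 8. Any epimerisation at C3 is harmless because trans is the stable isomer.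

**2. Step 6.**
- What may go wrong: addition of the peracid to the hindered acyclic ketone may be sluggish. This leaves time for epimerisation at C7 through the enol and for oxidation of the electron-rich rings.
- Fallback (from 10 back to 15, bypassing steps 5 and 6):
  - Reduction of the Weinreb amide with DIBAL-H (toluene, −78 °C) gives the (2S,3R)-aldehyde F5, whose unhindered carbonyl takes up mCPBA at 0 °C.
  - As known for 2-aryl-substituted aldehydes, the secondary benzylic carbon migrates with retention and gives the (1S,2S)-formate F6.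
  - The K2CO3/MeOH treatment of step 7 converts F6 into 15.

**3. Step 9.**
- What may go wrong: at the temperature the double [3,3] shift needs, loss of water from C7 may compete, either with closure by the freshly formed phenol or as elimination towards C8.
- Fallback (from 15 back to 20, replacing steps 8 and 9, no heating above 100 °C):
  - Bromination with NBS (1 equiv, CH2Cl2, −40 °C) should take place on the free phenol ring, the most activated arene, at its only open position para to OH. This gives the para-bromophenol F7.
  - Stille coupling of F7 with allyltributylstannane (Pd(PPh3)4, toluene, 100 °C) installs the allyl group directly and gives 20.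

## Further compounds

F1 | step 2 | racemic cis-3-(3,4-dimethoxyphenyl)-8-methoxy-4-methyl-3,4-dihydrocoumarin | COc1cccc2c1OC(=O)[C@@H](c1ccc(OC)c(OC)c1)[C@H]2C.COc1cccc2c1OC(=O)[C@H](c1ccc(OC)c(OC)c1)[C@@H]2C
F2 | step 2 | racemic trans-3-(3,4-dimethoxyphenyl)-8-methoxy-4-methyl-3,4-dihydrocoumarin | COc1cccc2c1OC(=O)[C@H](c1ccc(OC)c(OC)c1)[C@H]2C.COc1cccc2c1OC(=O)[C@@H](c1ccc(OC)c(OC)c1)[C@@H]2C
F3 | step 2 | (2S,3R)-2-(3,4-dimethoxyphenyl)-3-(2-hydroxy-3-methoxyphenyl)-N-[(S)-1-phenylethyl]butanamide | C[C@H](NC(=O)[C@H](c1ccc(OC)c(OC)c1)[C@@H](C)c1cccc(OC)c1O)c1ccccc1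
F4 | step 2 | (2R,3S)-2-(3,4-dimethoxyphenyl)-3-(2-hydroxy-3-methoxyphenyl)-N-[(S)-1-phenylethyl]butanamide | C[C@H](NC(=O)[C@@H](c1ccc(OC)c(OC)c1)[C@H](C)c1cccc(OC)c1O)c1ccccc1
F5 | step 6 | (2S,3R)-3-[2-(tert-butyldimethylsilyloxy)-3-methoxyphenyl]-2-(3,4-dimethoxyphenyl)butanal | O=C[C@H](c1ccc(OC)c(OC)c1)[C@@H](C)c1cccc(OC)c1O[Si](C)(C)C(C)(C)C
F6 | step 6 | (1S,2S)-2-[2-(tert-butyldimethylsilyloxy)-3-methoxyphenyl]-1-(3,4-dimethoxyphenyl)propyl formate | O=CO[C@H](c1ccc(OC)c(OC)c1)[C@@H](C)c1cccc(OC)c1O[Si](C)(C)C(C)(C)C
F7 | step 9 | 4-bromo-2-[(1S,2S)-1-(3,4-dimethoxyphenyl)-1-hydroxypropan-2-yl]-6-methoxyphenol | COc1cc(Br)cc([C@H](C)[C@H](O)c2ccc(OC)c(OC)c2)c1O
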